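**Retrosynthetic overview**

1. The target comes from its tri-O-methyl ether by one global ether cleavage (last step).
2. The tri-O-methyl ether is cut at C3–C1′ of the chlorinated isoflavone: an aryl radical from a 4-(isoflavon-8-yloxy)benzenediazonium salt adds to an open-chain o-hydroxyaryl enaminone, and the same operation closes the chlorinated pyran-4-one (O1–C2), the last ring formed.
3. The diazonium salt comes from the 8-(4-nitrophenoxy)isoflavone (reduction, diazotisation). Its pyran-4-one (the first ring formed) is closed from a deoxybenzoin, made by Friedel–Crafts acylation/ortho-demethylation of the SNAr ether of 2,6-dimethoxyphenol and 4-fluoronitrobenzene.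
4. The enaminone comes from 2-chloro-1,3-dimethoxybenzene (Friedel–Crafts acetylation/ortho-demethylation, amide acetal condensation), so chlorine is in place from the start.
5. Enabling feature: C3 of the chlorinated chromone sits between the C4 carbonyl and the O1–C2 enol ether, so with O1–C2 opened it is the nucleophilic α-carbon of an enaminone whose ortho-phenol (O1) can re-close the ring. On the central benzene ring C1′ is para to the ether oxygen, so a para-nitro group first activates the SNAr ether formation and then becomes the N2 leaving group at C1′.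

Key step: step 8

Remark: the target has no stereogenic centre or axis (all aryl–aryl and aryl–O bonds rotate freely), so it is achiral and needs no enantiocontrol; the only stereodescriptors in the route are the E double bonds of the enaminones.

**Route**

Step 1
Reactants: 1 2,6-dimethoxyphenol; 2 1-fluoro-4-nitrobenzene
Product: 3 1,3-dimethoxy-2-(4-nitrophenoxy)benzene
Conditions: K2CO3 (1.5 equiv), DMF, 90 °C
Reagents that add atoms: none
Why: Nucleophilic aromatic substitution (SNAr through a Meisenheimer complex), in which the phenoxide of 1 displaces the fluoride para to the nitro group; the small, strongly activated fluoroarene should tolerate the two flanking methoxy groups.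

Step 2
Reactants: 3 1,3-dimethoxy-2-(4-nitrophenoxy)benzene; 4 (4-methoxyphenyl)acetyl chloride
Product: 6 1-[2-hydroxy-4-methoxy-3-(4-nitrophenoxy)phenyl]-2-(4-methoxyphenyl)ethan-1-one, via dimethoxy ketone 5 (not isolated)
Conditions: AlCl3 (3.5 equiv), CH2Cl2, 0 °C to 40 °C; aq. HCl work-up
Reagents that add atoms: none
Why: Friedel–Crafts acylation should occur at C4 of the dimethoxy ring (para to one methoxy, ortho to the other; the nitrophenoxy ring is deactivated), after which the aluminium chelated between the new ketone and the neighbouring methoxy oxygen cleaves exactly that methyl ether (chelation-directed demethylation) and leaves the 4-methoxy and anisyl ethers intact.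

Step 3
Reactants: 6 1-[2-hydroxy-4-methoxy-3-(4-nitrophenoxy)phenyl]-2-(4-methoxyphenyl)ethan-1-one
Product: 8 7-methoxy-3-(4-methoxyphenyl)-8-(4-nitrophenoxy)-4H-chromen-4-one, via enaminone 7 (not isolated)
Conditions: DMF-DMA (3 equiv), toluene, 100 °C
Reagents that add atoms: N,N-dimethylformamide dimethyl acetal, COC(OC)N(C)C
Why: The amide acetal condenses at the doubly activated benzylic methylene to give enaminone 7, whose ortho-phenol adds to the aminovinyl carbon and expels dimethylamine (deoxybenzoin route to isoflavones), closing the pyran-4-one of the lower isoflavone.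

Step 4
Reactants: 8 7-methoxy-3-(4-methoxyphenyl)-8-(4-nitrophenoxy)-4H-chromen-4-one
Product: 9 8-(4-aminophenoxy)-7-methoxy-3-(4-methoxyphenyl)-4H-chromen-4-one
Conditions: Fe powder (6 equiv), AcOH/EtOH 1:4, 70 °C
Reagents that add atoms: none
Why: Béchamp-type dissolving-metal reduction takes the nitro group to the aniline by electron transfer and should leave the chromone enone, the methyl ethers and the diaryl ether untouched.

Step 5
Reactants: 9 8-(4-aminophenoxy)-7-methoxy-3-(4-methoxyphenyl)-4H-chromen-4-one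
Product: 10 4-{[7-methoxy-3-(4-methoxyphenyl)-4-oxo-4H-chromen-8-yl]oxy}benzenediazonium tetrafluoroborate
Conditions: t-BuONO (1.3 equiv), HBF4 (48% aq., 2.5 equiv), MeCN/EtOH, 0 °C; precipitation with Et2O
Reagents that add atoms: tert-butyl nitrite, CC(C)(C)ON=O; tetrafluoroboric acid, [H+].F[B-](F)(F)F
Why: Diazotisation of the aniline by the nitrosonium ion generated from the alkyl nitrite and acid should give the diazonium tetrafluoroborate as a filterable solid; the molecule carries no free phenol or amine, so azo self-coupling is not possible.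

Step 6
Reactants: 11 2-chloro-1,3-dimethoxybenzene; 12 acetyl chloride
Product: 14 1-(3-chloro-2-hydroxy-4-methoxyphenyl)ethan-1-one, via dimethoxy acetophenone 13 (not isolated)
Conditions: AlCl3 (2.5 equiv), CH2Cl2, 0 °C to 40 °C; aq. HCl work-up
Reagents that add atoms: none
Why: Friedel–Crafts acetylation should go to the only doubly activated position (para to one methoxy, ortho to the other), and the carbonyl-bound aluminium then cleaves the methyl ether lying between the acetyl group and chlorine (chelation-directed demethylation).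

Step 7
Reactants: 14 1-(3-chloro-2-hydroxy-4-methoxyphenyl)ethan-1-one
Product: 15 (E)-1-(3-chloro-2-hydroxy-4-methoxyphenyl)-3-(dimethylamino)prop-2-en-1-one
Conditions: DMF-DMA (2 equiv), toluene, 90 °C
Reagents that add atoms: N,N-dimethylformamide dimethyl acetal, COC(OC)N(C)C
Why: Condensation of the methyl ketone with the amide acetal (enaminone formation) should give the push–pull (E)-enaminone, in which the hydrogen-bonded ortho-phenol stays free and no ring closure occurs without an electrophile or acid.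

Step 8
Reactants: 10 4-{[7-methoxy-3-(4-methoxyphenyl)-4-oxo-4H-chromen-8-yl]oxy}benzenediazonium tetrafluoroborate; 15 (E)-1-(3-chloro-2-hydroxy-4-methoxyphenyl)-3-(dimethylamino)prop-2-en-1-one (2.5 equiv)
Product: 17 8-chloro-7-methoxy-3-(4-{[7-methoxy-3-(4-methoxyphenyl)-4-oxo-4H-chromen-8-yl]oxy}phenyl)-4H-chromen-4-one, via α-aryl enaminone 16 (not isolated)
Conditions: eosin Y (2 mol %), DMSO, green LEDs (530 nm), 20 °C, N2; 10 added in portions to 15
Reagents that add atoms: none
Why: Green light excites eosin Y, which reduces the diazonium ion of 10 by single-electron transfer; loss of N2 gives the aryl radical, which adds to the electron-rich α-carbon of enaminone 15 (the future C3), and the N-stabilised α-amino radical is oxidised (by the eosin Y radical cation or by a further diazonium ion in a chain) to an iminium ion that loses its α-proton to give α-aryl enaminone 16. The closest known reaction type is the photoredox Meerwein-type C–H arylation/annulation of o-hydroxyaryl enaminones with aryl onium salts, which gives isoflavones. The pyran-4-one then closes by attack of the ortho-phenol on the aminovinyl carbon (future C2; 6-endo-trig oxa-Michael on the enaminone, equivalently 6-exo-trig on its iminium tautomer) and elimination of dimethylamine, which also takes up the HBF4. No stereocentre is formed. The step needs attack at the α-carbon only, secured by the push–pull polarisation of the enaminone (only α-attack gives the nitrogen-stabilised radical), and it needs the radical pathway to outrun polar azo coupling, which is favoured by the weakly electrophilic para-aryloxy diazonium ion, its portionwise addition to excess 15 under irradiation, and the absence of any free phenol or amine in 10. The aryl chloride, the second chromone and the methyl ethers should be inert to these metal-free, room-temperature conditions.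

Step 9
Reactants: 17 8-chloro-7-methoxy-3-(4-{[7-methoxy-3-(4-methoxyphenyl)-4-oxo-4H-chromen-8-yl]oxy}phenyl)-4H-chromen-4-one
Product: 18 Bisoflavolin J, 8-chloro-7-hydroxy-3-(4-{[7-hydroxy-3-(4-hydroxyphenyl)-4-oxo-4H-chromen-8-yl]oxy}phenyl)-4H-chromen-4-one
Conditions: BBr3 (12 equiv), CH2Cl2, −78 °C to rt; then MeOH, H2O
Reagents that add atoms: none
Why: Boron tribromide coordinates each methoxy oxygen and bromide cleaves the O–CH3 bond by SN2 (Lewis-acid ether cleavage); the diaryl ether offers no sp3 carbon for this attack, and the aryl chloride and both pyranones should survive, so all three phenols are freed in one operation.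

**Compound list**

1 | 2,6-dimethoxyphenol | COc1cccc(OC)c1O | starting material
2 | 1-fluoro-4-nitrobenzene | O=[N+]([O-])c1ccc(F)cc1 | starting material
3 | 1,3-dimethoxy-2-(4-nitrophenoxy)benzene | COc1cccc(OC)c1Oc1ccc([N+](=O)[O-])cc1 | intermediate
4 | (4-methoxyphenyl)acetyl chloride | COc1ccc(CC(=O)Cl)cc1 | starting material
5 | 1-[2,4-dimethoxy-3-(4-nitrophenoxy)phenyl]-2-(4-methoxyphenyl)ethan-1-one | COc1ccc(CC(=O)c2ccc(OC)c(Oc3ccc([N+](=O)[O-])cc3)c2OC)cc1 | intermediate (not isolated)
6 | 1-[2-hydroxy-4-methoxy-3-(4-nitrophenoxy)phenyl]-2-(4-methoxyphenyl)ethan-1-one | COc1ccc(CC(=O)c2ccc(OC)c(Oc3ccc([N+](=O)[O-])cc3)c2O)cc1 | intermediate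
7 | (E)-3-(dimethylamino)-1-[2-hydroxy-4-methoxy-3-(4-nitrophenoxy)phenyl]-2-(4-methoxyphenyl)prop-2-en-1-one | CN(C)/C=C(\c1ccc(OC)cc1)C(=O)c1ccc(OC)c(Oc2ccc([N+](=O)[O-])cc2)c1O | intermediate (not isolated)
8 | 7-methoxy-3-(4-methoxyphenyl)-8-(4-nitrophenoxy)-4H-chromen-4-one | COc1ccc(-c2coc3c(Oc4ccc([N+](=O)[O-])cc4)c(OC)ccc3c2=O)cc1 | intermediate
9 | 8-(4-aminophenoxy)-7-methoxy-3-(4-methoxyphenyl)-4H-chromen-4-one | COc1ccc(-c2coc3c(Oc4ccc(N)cc4)c(OC)ccc3c2=O)cc1 | intermediate
10 | 4-{[7-methoxy-3-(4-methoxyphenyl)-4-oxo-4H-chromen-8-yl]oxy}benzenediazonium tetrafluoroborate | COc1ccc(-c2coc3c(Oc4ccc([N+]#N)cc4)c(OC)ccc3c2=O)cc1.F[B-](F)(F)F | intermediate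
11 | 2-chloro-1,3-dimethoxybenzene | COc1cccc(OC)c1Cl | starting material
12 | acetyl chloride | CC(=O)Cl | starting material
13 | 1-(3-chloro-2,4-dimethoxyphenyl)ethan-1-one | CC(=O)c1ccc(OC)c(Cl)c1OC | intermediate (not isolated)
14 | 1-(3-chloro-2-hydroxy-4-methoxyphenyl)ethan-1-one | CC(=O)c1ccc(OC)c(Cl)c1O | intermediate
15 | (E)-1-(3-chloro-2-hydroxy-4-methoxyphenyl)-3-(dimethylamino)prop-2-en-1-one | CN(C)/C=C/C(=O)c1ccc(OC)c(Cl)c1O | intermediate
16 | (E)-1-(3-chloro-2-hydroxy-4-methoxyphenyl)-3-(dimethylamino)-2-(4-{[7-methoxy-3-(4-methoxyphenyl)-4-oxo-4H-chromen-8-yl]oxy}phenyl)prop-2-en-1-one | CN(C)/C=C(\c1ccc(Oc2c(OC)ccc3c(=O)c(-c4ccc(OC)cc4)coc23)cc1)C(=O)c1ccc(OC)c(Cl)c1O | intermediate (not isolated)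
17 | 8-chloro-7-methoxy-3-(4-{[7-methoxy-3-(4-methoxyphenyl)-4-oxo-4H-chromen-8-yl]oxy}phenyl)-4H-chromen-4-one | COc1ccc(-c2coc3c(Oc4ccc(-c5coc6c(Cl)c(OC)ccc6c5=O)cc4)c(OC)ccc3c2=O)cc1 | intermediate
18 | Bisoflavolin J, 8-chloro-7-hydroxy-3-(4-{[7-hydroxy-3-(4-hydroxyphenyl)-4-oxo-4H-chromen-8-yl]oxy}phenyl)-4H-chromen-4-one | O=c1c(-c2ccc(Oc3c(O)ccc4c(=O)c(-c5ccc(O)cc5)coc34)cc2)coc2c(Cl)c(O)ccc12 | target

**Step count and risks**

Total step count: 9. Longest linear sequence: 7 steps (steps 1, 2, 3, 4, 5, 8, 9).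

Steps most likely to fail:

1. Step 8. Polar azo coupling of the diazonium cation at the nucleophilic α-carbon of the enaminone may outrun the radical pathway, and the aryl radical may be lost by hydrogen abstraction from the solvent. The fallback sets out from 15 and 10 and comes back at 17. Enaminone 15 with I2 (CHCl3, rt) should undergo iodination/ring closure to 8-chloro-3-iodo-7-methoxy-4H-chromen-4-one F1. Diazonium salt 10 with bis(pinacolato)diboron (MeOH, rt) should give 7-methoxy-3-(4-methoxyphenyl)-8-[4-(4,4,5,5-tetramethyl-1,3,2-dioxaborolan-2-yl)phenoxy]-4H-chromen-4-one F2. Suzuki–Miyaura coupling of F1 with F2 (Pd(dppf)Cl2, K2CO3, dioxane/H2O, 80 °C) forms the same C3–C1′ bond and should give 17, the C8–Cl bond being inert beside the C3–I bond.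

2. Step 2. The arylacetyl chloride may be consumed by self-acylation at its own activated anisyl ring or by ketene formation before it acylates the hindered arene, and the ether cleavage may overrun to the 4-methoxy group. The fallback sets out from 3 (with 12) and comes back at 8; it brings in the anisyl ring by cross-coupling instead of with the acyl chloride. Acetylation of 3 with 12 (AlCl3, CH2Cl2, 0 °C) should give 1-[2,4-dimethoxy-3-(4-nitrophenoxy)phenyl]ethan-1-one F3. BCl3 (CH2Cl2, −78 to 0 °C) should cleave only the chelated ether to 1-[2-hydroxy-4-methoxy-3-(4-nitrophenoxy)phenyl]ethan-1-one F4. DMF-DMA (toluene, 90 °C) should give (E)-3-(dimethylamino)-1-[2-hydroxy-4-methoxy-3-(4-nitrophenoxy)phenyl]prop-2-en-1-one F5, and I2 (CHCl3, rt) should close it to 3-iodo-7-methoxy-8-(4-nitrophenoxy)-4H-chromen-4-one F6. Suzuki–Miyaura coupling of F6 with commercial 4-methoxyphenylboronic acid (Pd(PPh3)4, Na2CO3, dioxane/H2O, 80 °C) should give 8.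

3. Step 9. Cleavage may stop at the two hindered, carbonyl-deactivated 7-methoxy groups, partly demethylated boron chelates may precipitate before conversion is complete, and forcing may open the pyranones. The fallback sets out from 8 and 14 and comes back at 18; it exchanges methyl for acetyl on the small halves before they are joined, so the last step becomes a mild ester cleavage.
   - Lower half: BBr3 on 8 should give 7-hydroxy-3-(4-hydroxyphenyl)-8-(4-nitrophenoxy)-4H-chromen-4-one F7. Ac2O/pyridine should give 4-[7-acetoxy-8-(4-nitrophenoxy)-4-oxo-4H-chromen-3-yl]phenyl acetate F8. H2 over sulfided Pt/C (EtOAc, rt) should give 4-[7-acetoxy-8-(4-aminophenoxy)-4-oxo-4H-chromen-3-yl]phenyl acetate F9. t-BuONO/HBF4 (MeCN, 0 °C) should give 4-{[7-acetoxy-3-(4-acetoxyphenyl)-4-oxo-4H-chromen-8-yl]oxy}benzenediazonium tetrafluoroborate F10.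
   - Upper half: BBr3 on 14 should give 1-(3-chloro-2,4-dihydroxyphenyl)ethan-1-one F11. tert-Butoxybis(dimethylamino)methane (toluene, 60 °C), which cannot O-methylate, should give (E)-1-(3-chloro-2,4-dihydroxyphenyl)-3-(dimethylamino)prop-2-en-1-one F12.
   - Coupling and release: F10 and F12 under the conditions of step 8 should pass through (E)-2-(4-{[7-acetoxy-3-(4-acetoxyphenyl)-4-oxo-4H-chromen-8-yl]oxy}phenyl)-1-(3-chloro-2,4-dihydroxyphenyl)-3-(dimethylamino)prop-2-en-1-one F13 (not isolated) to 4-[7-acetoxy-8-{4-(8-chloro-7-hydroxy-4-oxo-4H-chromen-3-yl)phenoxy}-4-oxo-4H-chromen-3-yl]phenyl acetate F14. K2CO3 in MeOH (rt) should then give 18.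

Further compounds
F1 | step 8 | 8-chloro-3-iodo-7-methoxy-4H-chromen-4-one | COc1ccc2c(=O)c(I)coc2c1Cl
F2 | step 8 | 7-methoxy-3-(4-methoxyphenyl)-8-[4-(4,4,5,5-tetramethyl-1,3,2-dioxaborolan-2-yl)phenoxy]-4H-chromen-4-one | COc1ccc(-c2coc3c(Oc4ccc(B5OC(C)(C)C(C)(C)O5)cc4)c(OC)ccc3c2=O)cc1
F3 | step 2 | 1-[2,4-dimethoxy-3-(4-nitrophenoxy)phenyl]ethan-1-one | CC(=O)c1ccc(OC)c(Oc2ccc([N+](=O)[O-])cc2)c1OC
F4 | step 2 | 1-[2-hydroxy-4-methoxy-3-(4-nitrophenoxy)phenyl]ethan-1-one | CC(=O)c1ccc(OC)c(Oc2ccc([N+](=O)[O-])cc2)c1O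
F5 | step 2 | (E)-3-(dimethylamino)-1-[2-hydroxy-4-methoxy-3-(4-nitrophenoxy)phenyl]prop-2-en-1-one | CN(C)/C=C/C(=O)c1ccc(OC)c(Oc2ccc([N+](=O)[O-])cc2)c1O
F6 | step 2 | 3-iodo-7-methoxy-8-(4-nitrophenoxy)-4H-chromen-4-one | COc1ccc2c(=O)c(I)coc2c1Oc1ccc([N+](=O)[O-])cc1
F7 | step 9 | 7-hydroxy-3-(4-hydroxyphenyl)-8-(4-nitrophenoxy)-4H-chromen-4-one | O=c1c(-c2ccc(O)cc2)coc2c(Oc3ccc([N+](=O)[O-])cc3)c(O)ccc12
F8 | step 9 | 4-[7-acetoxy-8-(4-nitrophenoxy)-4-oxo-4H-chromen-3-yl]phenyl acetate | CC(=O)Oc1ccc(-c2coc3c(Oc4ccc([N+](=O)[O-])cc4)c(OC(C)=O)ccc3c2=O)cc1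
F9 | step 9 | 4-[7-acetoxy-8-(4-aminophenoxy)-4-oxo-4H-chromen-3-yl]phenyl acetate | CC(=O)Oc1ccc(-c2coc3c(Oc4ccc(N)cc4)c(OC(C)=O)ccc3c2=O)cc1
F10 | step 9 | 4-{[7-acetoxy-3-(4-acetoxyphenyl)-4-oxo-4H-chromen-8-yl]oxy}benzenediazonium tetrafluoroborate | CC(=O)Oc1ccc(-c2coc3c(Oc4ccc([N+]#N)cc4)c(OC(C)=O)ccc3c2=O)cc1.F[B-](F)(F)F
F11 | step 9 | 1-(3-chloro-2,4-dihydroxyphenyl)ethan-1-one | CC(=O)c1ccc(O)c(Cl)c1O
F12 | step 9 | (E)-1-(3-chloro-2,4-dihydroxyphenyl)-3-(dimethylamino)prop-2-en-1-one | CN(C)/C=C/C(=O)c1ccc(O)c(Cl)c1O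
F13 | step 9 | (E)-2-(4-{[7-acetoxy-3-(4-acetoxyphenyl)-4-oxo-4H-chromen-8-yl]oxy}phenyl)-1-(3-chloro-2,4-dihydroxyphenyl)-3-(dimethylamino)prop-2-en-1-one | CN(C)/C=C(\c1ccc(Oc2c(OC(C)=O)ccc3c(=O)c(-c4ccc(OC(C)=O)cc4)coc23)cc1)C(=O)c1ccc(O)c(Cl)c1O
F14 | step 9 | 4-[7-acetoxy-8-{4-(8-chloro-7-hydroxy-4-oxo-4H-chromen-3-yl)phenoxy}-4-oxo-4H-chromen-3-yl]phenyl acetate | CC(=O)Oc1ccc(-c2coc3c(Oc4ccc(-c5coc6c(Cl)c(O)ccc6c5=O)cc4)c(OC(C)=O)ccc3c2=O)cc1
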